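## Retrosynthetic overview

- **Feature.** The plan rests on the cyclopentane C1–C2–C3–C4–C5, in which the oxygenated C4 stands next to the ring-fusion C5–H. This ring is the cyclohexenone ring of the Robinson annulation product of 2-methylcycloheptane-1,3-dione, less one carbon (Cx, between C3 and C4).
- **Ring order.** The seven-membered ring (C1, C5–C10) is bought. The six-membered ring is annulated onto it (Michael addition, then asymmetric aldol condensation, which sets C1). It is then contracted to the five-membered ring by benzilic acid rearrangement of the Cx/C4 diketone (new bond C3–C4), and Cx leaves as CO2.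
- **C6.** C6 stays CH2 during the contraction, because an oxygen there would be β to the C4 carbonyl and would be lost by retro-aldol or E1cB in hot KOH. It is introduced afterwards from the C4 ketone by imine-directed copper C–H hydroxylation. Isopropylcerium addition then fixes C4 and locks C5.
- **Endgame.** The C10 ketal is turned in sequence into the C9=C10 alkene, the C8 enone, the 9α,10α-diol and the C8 methylene. O6 is esterified, and a hydroxyl-directed epoxidation of C8=C14 ends the route.

Key step: step 7

**Numbering.** C1 is the methyl-bearing fusion carbon, C2/C3 the ring CH2 groups, C4 the carbinol carbon, C5 the fusion CH. C6–C10 run round the seven-membered ring, with C10 on C1. C14 is the carbon on C8 and C15 the angular methyl. Cx is the extra six-ring carbon between C3 and C4. β is the face of C15 and α the opposite face.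

**Assumption.** The sense of induction of amine catalysts cannot be carried over safely from the six-membered dione series to the seven-membered one. The catalyst antipode that leads to the (S)-enedione is therefore used in step 3; both antipodes are available.

## Route

**Step 1**
Reactants: 1 cycloheptane-1,3-dione; 2 iodomethane
Product: 3 2-methylcycloheptane-1,3-dione
Conditions: MeI (1.1 equiv), K2CO3, acetone, 50 °C
Reagents that add atoms: iodomethane CI
Why: C-alkylation of the stabilised 1,3-diketone enolate with a soft electrophile and a weak base should give the 2-methyl dione, and no stereocentre is formed.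

**Step 2**
Reactants: 3 2-methylcycloheptane-1,3-dione; 4 methyl vinyl ketone
Product: 5 2-methyl-2-(3-oxobutyl)cycloheptane-1,3-dione
Conditions: MVK (1.5 equiv), Et3N (cat.), CH2Cl2, rt
Reagents that add atoms: methyl vinyl ketone CC(=O)C=C
Why: Amine-catalysed Michael addition (first half of a Robinson annulation) builds the quaternary but still prochiral C1 and brings in C2, C3, Cx and C4.

**Step 3**
Reactants: 5 2-methyl-2-(3-oxobutyl)cycloheptane-1,3-dione
Product: 6 (S)-4a-methyl-4,4a,6,7,8,9-hexahydro-3H-benzo[7]annulene-2,5-dione (six–seven enedione: enone Cx(=O)–C4H=C5, C10 ketone, C1 S)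
Conditions: tert-leucine-derived primary–tertiary diamine (N1,N1-diethyl-3,3-dimethylbutane-1,2-diamine)·TfOH (10 mol %), 3-nitrobenzoic acid (10 mol %), neat, 60 °C; recrystallisation
Reagents that add atoms: none
Why: Enamine-mediated intramolecular aldol condensation of Hajos–Parrish–Eder–Sauer–Wiechert type closes the six-membered ring, and by choosing one of the two enantiotopic ring carbonyls the chiral amine sets C1.

**Step 4**
Reactants: 6 (S)-enedione
Product: 7 C10 ethylene ketal of 6
Conditions: TMSOCH2CH2OTMS, TMSOTf (cat.), CH2Cl2, −78 → −20 °C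
Reagents that add atoms: 1,2-bis(trimethylsiloxy)ethane C[Si](C)(C)OCCO[Si](C)(C)C
Why: Noyori ketalisation under kinetic conditions should take the saturated C10 ketone in preference to the less electrophilic enone carbonyl and leave C4=C5 in place.

**Step 5**
Reactants: 7 enone ketal
Product: 8 4β,5β-epoxy ketone (the α-epoxide, if formed, serves equally)
Conditions: 30% aq H2O2, NaOH (cat.), MeOH, 0 °C
Reagents that add atoms: hydrogen peroxide OO
Why: Weitz–Scheffer nucleophilic epoxidation attacks only the electron-poor C4=C5 bond, and its facial outcome is irrelevant because C4 and C5 both become sp2 again in step 6.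

**Step 6**
Reactants: 8 epoxy ketone
Product: 9 diosphenol (C4 enol, C4=C5, Cx ketone, C10 ketal)
Conditions: KOH (3 equiv), t-BuOH/H2O 1:1, 70 °C, argon; cold 1 M KHSO4
Reagents that add atoms: potassium hydroxide [K+].[OH-]
Why: In this base-mediated epoxy ketone to diosphenol isomerisation, hydroxide opens the epoxide at the carbonyl-activated C4 and the C5 hydroxyl then leaves by E1cB; the dioxolane tolerates these conditions, whereas the usual acid-catalysed variant would endanger it.

**Step 7**
Reactants: 9 diosphenol
Product: 11 trans-hydroazulene 4-hydroxy-4-carboxylic acid C10 ketal, via trans-fused 1,2-diketone 10 (not isolated)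
Conditions: KOH (20 equiv), n-PrOH/H2O 1:1, degassed, argon, reflux; cold 1 M KHSO4 to pH 3
Reagents that add atoms: potassium hydroxide [K+].[OH-]
Why: The potassium diosphenolate of 9 equilibrates by C-protonation at C5 with the diketone 10, hydroxide adds to the less hindered carbonyl Cx, and the alkoxide collapses with a 1,2-shift of C3 from Cx to the neighbouring carbonyl carbon C4, made irreversible by carboxylate formation (addition at C4 with shift of C5 would give the same constitution). The closest known reaction is the benzilic acid ring contraction of cyclic 1,2-diketones and diosphenols, for example of steroidal ring A diosphenols to A-nor hydroxy acids. The cyclopentane C1–C5 is closed by this ring contraction and not by a cyclisation: the new C3–C4 bond replaces C3–Cx, and Cx–C4 remains as the bond to the exocyclic carboxyl group. C5 is set under Curtin–Hammett conditions by the protonation equilibrium, the trans-diketone with both fusion bonds equatorial on a chair ring A being the form expected to rearrange, and it is frozen once C4 is sp3; C4 (drawn with OH on the C15 face) is set by the face on which C3 arrives and need not be controlled because step 8 erases it. The step needs the rearrangement to outrun aldol, elimination and autoxidation: C6 carries no leaving group, C10 is a base-stable dioxolane, C1 is quaternary, and oxygen is excluded so that the enolate is not cleaved oxidatively.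

**Step 8**
Reactants: 11 hydroxy acid
Product: 12 trans-fused C4 ketone (5α-H), C10 ketal
Conditions: Pb(OAc)4, pyridine, CH2Cl2, 0 °C
Reagents that add atoms: none
Why: Oxidative decarboxylation of the α-hydroxy acid (glycol-cleavage type) expels Cx as CO2 and erases C4, and the cold buffered medium should leave the newly epimerisable C5 untouched.

**Step 9**
Reactants: 12 C4 ketone; 13 2-picolylamine
Product: 14 (E)-N-(2-pyridylmethyl) ketimine of 12
Conditions: 2-picolylamine (1.5 equiv), TsOH·H2O (1 mol %), 4 Å MS, toluene, 60 °C
Reagents that add atoms: 2-picolylamine NCc1ccccn1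
Why: In this ketimine condensation the picolyl arm should settle anti to the more substituted C5, so that the nitrogen lone pair, and later the copper bound to it, points towards C6.

**Step 10**
Reactants: 14 picolyl ketimine
Product: 16 6α-hydroxy C4 ketone C10 ketal, via 6α-hydroxy picolylimine 15 (not isolated)
Conditions: Cu(NO3)2·3H2O (1.2 equiv), 30% aq H2O2, acetone/MeOH, rt; then aq Na2H2(edta), pH 5–6, EtOAc
Reagents that add atoms: hydrogen peroxide OO; water O
Why: Imine-directed copper-mediated C(sp3)–H hydroxylation is known for picolylimines of trans-fused five-ring ketones (steroid ring D, giving the equatorial alcohol in the neighbouring ring with retention); here the matching bond is the equatorial 6α-H syn to H5, which sets C6, and the mildly acidic edta work-up removes divalent copper and hydrolyses the imine.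

**Step 11**
Reactants: 16 β-hydroxy ketone
Product: 17 6α-TBS ether of 16
Conditions: TBSOTf, 2,6-lutidine, CH2Cl2, −78 → 0 °C
Reagents that add atoms: tert-butyldimethylsilyl triflate CC(C)(C)[Si](C)(C)OS(=O)(=O)C(F)(F)F
Why: Silylation with a hindered pyridine base masks O6 as a poor leaving group without enolising the ketone, so C5 and C6 are kept.

**Step 12**
Reactants: 17 silyloxy ketone; 18 isopropylmagnesium chloride
Product: 19 tertiary alcohol (4β-OH, 4α-isopropyl, 5α-H, 6α-OTBS, C10 ketal)
Conditions: iPrMgCl, anhydrous CeCl3, THF, −78 °C; aq NH4Cl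
Reagents that add atoms: isopropylmagnesium chloride CC(C)[Mg]Cl
Why: Organocerium 1,2-addition suppresses enolisation, silanolate elimination and β-hydride reduction; the reagent should come from the α face past H5, since the β face of the cyclopentanone is closed by C6 and C15, which sets C4 and removes the acidity of H5.

**Step 13**
Reactants: 19 tertiary alcohol ketal
Product: 20 C10 ketone
Conditions: PPTS, acetone/H2O 9:1, 55 °C
Reagents that add atoms: water O
Why: Mild acid hydrolysis of the sterically compressed neopentyl dioxolane should spare the secondary TBS ether and the tertiary alcohol.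

**Step 14**
Reactants: 20 C10 ketone
Product: 21 C9=C10 enol triflate
Conditions: KN(SiMe3)2 (2.3 equiv), THF, −78 °C; PhNTf2; aq NH4Cl
Reagents that add atoms: N-phenylbis(trifluoromethanesulfonimide) O=S(=O)(N(c1ccccc1)S(=O)(=O)C(F)(F)F)C(F)(F)F
Why: In this enolate O-sulfonylation C9 is the only enolisable position because C1 is quaternary, and the extra base merely holds the crowded tertiary alcohol as its alkoxide at a temperature where silyl migration is not expected.

**Step 15**
Reactants: 21 enol triflate
Product: 22 C9=C10 alkene
Conditions: Pd(OAc)2 (5 mol %), PPh3, HCO2H, Et3N, DMF, 60 °C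
Reagents that add atoms: none
Why: Palladium-catalysed formate reduction of the vinyl triflate replaces OTf by H without moving the double bond.

**Step 16**
Reactants: 22 alkene
Product: 23 C9=C10 en-8-one
Conditions: Rh2(cap)4 (cap = caprolactamate, 1 mol %), 70% aq TBHP, ClCH2CH2Cl, 40 °C
Reagents that add atoms: tert-butyl hydroperoxide CC(C)(C)OO
Why: In this catalytic allylic oxidation with TBHP, C8 is the only allylic C–H position because C1 is quaternary, and the allyl radical should be captured at C8 in preference to the neopentyl C10.

**Step 17**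
Reactants: 23 enone
Product: 24 9α,10α-dihydroxy-8-ketone
Conditions: OsO4 (5 mol %), NMO, acetone/H2O, rt
Reagents that add atoms: N-methylmorpholine N-oxide C[N+]1([O-])CCOCC1; water O
Why: Upjohn dihydroxylation adds both oxygens suprafacially and should come from the α face, opposite the axial C15 methyl on the adjacent C1, which sets C9 and C10 as the cis α-diol.

**Step 18**
Reactants: 24 diol ketone
Product: 25 9,10-acetonide
Conditions: Me2C(OMe)2, PPTS (cat.), CH2Cl2, rt
Reagents that add atoms: 2,2-dimethoxypropane COC(C)(C)OC
Why: Transketalisation of the cis-1,2-diol blocks α-ketol isomerisation and leaves the tertiary alcohol free.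

**Step 19**
Reactants: 25 acetonide ketone; 26 methyltriphenylphosphonium bromide
Product: 27 C8 exocyclic methylene compound
Conditions: Ph3PCH3Br, KOtBu, THF, 0 °C; then 25, 0 °C → rt
Reagents that add atoms: methyltriphenylphosphonium bromide C[P+](c1ccccc1)(c1ccccc1)c1ccccc1.[Br-]
Why: Wittig methylenation of the unhindered C8 ketone brings in C14, and with only poor leaving groups (silyl ether, acetonide) in the β positions addition should be faster than enolisation and elimination.

**Step 20**
Reactants: 27 silyl ether
Product: 28 4β,6α-diol acetonide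
Conditions: TBAF, THF, 40 °C
Reagents that add atoms: none
Why: Fluoride desilylation frees O6 while the acetonide keeps O9 and O10 masked.

**Step 21**
Reactants: 28 diol; 29 isovaleric anhydride
Product: 30 6α-isovalerate acetonide
Conditions: (iBuCO)2O, DMAP, pyridine, CH2Cl2, rt
Reagents that add atoms: isovaleric anhydride CC(C)CC(=O)OC(=O)CC(C)C
Why: DMAP-catalysed acylation takes the only free secondary hydroxyl, and the tertiary C4 alcohol flanked by the isopropyl group should not react.

**Step 22**
Reactants: 30 ester acetonide
Product: 31 8(14)-ene-4β,9α,10α-triol 6α-isovalerate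
Conditions: AcOH/H2O 4:1, 45 °C
Reagents that add atoms: none
Why: Mild aqueous acid cleaves the acetonide without ionising the allylic C9–O bond, dehydrating C4 or touching the ester.

**Step 23**
Reactants: 31 allylic diol
Product: 32 target CNP0307265.1
Conditions: VO(acac)2 (5 mol %), TBHP (decane), CH2Cl2, 0 °C
Reagents that add atoms: tert-butyl hydroperoxide CC(C)(C)OO
Why: In this hydroxyl-directed vanadium epoxidation the vanadate ester of the allylic 9α-OH, supported by the 10α-OH, should deliver oxygen to the α face of C8=C14 and so set C8 with the epoxide oxygen cis to O9.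

## Compound list

1 | cycloheptane-1,3-dione | O=C1CCCCC(=O)C1 | starting material
2 | iodomethane | CI | starting material
3 | 2-methylcycloheptane-1,3-dione | CC1C(=O)CCCCC1=O | intermediate
4 | methyl vinyl ketone | CC(=O)C=C | starting material
5 | 2-methyl-2-(3-oxobutyl)cycloheptane-1,3-dione | CC(=O)CCC1(C)C(=O)CCCCC1=O | intermediate
6 | (S)-six–seven enedione | C[C@]12CCC(=O)C=C1CCCCC2=O | intermediate
7 | C10 ethylene ketal of 6 | C[C@]12CCC(=O)C=C1CCCCC23OCCO3 | intermediate
8 | 4β,5β-epoxy ketone | C[C@]12CCC(=O)[C@@H]3O[C@]13CCCCC24OCCO4 | intermediate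
9 | diosphenol | C[C@]12CCC(=O)C(O)=C1CCCCC23OCCO3 | intermediate
10 | trans-fused six–seven 1,2-diketone (5α-H), C10 ketal | C[C@]12CCC(=O)C(=O)[C@@H]1CCCCC23OCCO3 | intermediate
11 | trans-hydroazulene C4 hydroxy acid (OH β as drawn), C10 ketal | C[C@]12CC[C@@](O)(C(O)=O)[C@@H]1CCCCC23OCCO3 | intermediate
12 | trans-fused C4 ketone, C10 ketal | C[C@]12CCC(=O)[C@@H]1CCCCC23OCCO3 | intermediate
13 | 2-picolylamine | NCc1ccccn1 | starting material
14 | (E)-picolyl ketimine of 12 | C[C@]12CC/C(=N\Cc3ccccn3)[C@@H]1CCCCC23OCCO3 | intermediate
15 | 6α-hydroxy picolylimine | C[C@]12CC/C(=N\Cc3ccccn3)[C@@H]1[C@@H](O)CCCC23OCCO3 | intermediate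
16 | 6α-hydroxy C4 ketone, C10 ketal | C[C@]12CCC(=O)[C@@H]1[C@@H](O)CCCC23OCCO3 | intermediate
17 | 6α-TBS ether of 16 | C[C@]12CCC(=O)[C@@H]1[C@@H](O[Si](C)(C)C(C)(C)C)CCCC23OCCO3 | intermediate
18 | isopropylmagnesium chloride | CC(C)[Mg]Cl | starting material
19 | 4β-hydroxy-4α-isopropyl 6α-OTBS C10 ketal | C[C@]12CC[C@@](O)(C(C)C)[C@@H]1[C@@H](O[Si](C)(C)C(C)(C)C)CCCC23OCCO3 | intermediate
20 | C10 ketone | C[C@]12CC[C@@](O)(C(C)C)[C@@H]1[C@@H](O[Si](C)(C)C(C)(C)C)CCCC2=O | intermediate
21 | C9=C10 enol triflate | C[C@]12CC[C@@](O)(C(C)C)[C@@H]1[C@@H](O[Si](C)(C)C(C)(C)C)CCC=C2OS(=O)(=O)C(F)(F)F | intermediate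
22 | C9=C10 alkene | C[C@]12CC[C@@](O)(C(C)C)[C@@H]1[C@@H](O[Si](C)(C)C(C)(C)C)CCC=C2 | intermediate
23 | C9=C10 en-8-one | C[C@]12CC[C@@](O)(C(C)C)[C@@H]1[C@@H](O[Si](C)(C)C(C)(C)C)CC(=O)C=C2 | intermediate
24 | 9α,10α-dihydroxy-8-ketone | C[C@]12CC[C@@](O)(C(C)C)[C@@H]1[C@@H](O[Si](C)(C)C(C)(C)C)CC(=O)[C@@H](O)[C@H]2O | intermediate
25 | 9,10-acetonide 8-ketone | C[C@]12CC[C@@](O)(C(C)C)[C@@H]1[C@@H](O[Si](C)(C)C(C)(C)C)CC(=O)[C@H]3OC(C)(C)O[C@@H]23 | intermediate
26 | methyltriphenylphosphonium bromide | C[P+](c1ccccc1)(c1ccccc1)c1ccccc1.[Br-] | starting material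
27 | C8 methylene acetonide, 6α-OTBS | C[C@]12CC[C@@](O)(C(C)C)[C@@H]1[C@@H](O[Si](C)(C)C(C)(C)C)CC(=C)[C@H]3OC(C)(C)O[C@@H]23 | intermediate
28 | C8 methylene acetonide, 4β,6α-diol | C[C@]12CC[C@@](O)(C(C)C)[C@@H]1[C@@H](O)CC(=C)[C@H]3OC(C)(C)O[C@@H]23 | intermediate
29 | isovaleric anhydride | CC(C)CC(=O)OC(=O)CC(C)C | starting material
30 | 6α-isovalerate acetonide | C[C@]12CC[C@@](O)(C(C)C)[C@@H]1[C@@H](OC(=O)CC(C)C)CC(=C)[C@H]3OC(C)(C)O[C@@H]23 | intermediate
31 | 8(14)-ene-4β,9α,10α-triol 6α-isovalerate | C[C@]12CC[C@@](O)(C(C)C)[C@@H]1[C@@H](OC(=O)CC(C)C)CC(=C)[C@@H](O)[C@H]2O | intermediate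
32 | CNP0307265.1 | CC(C)CC(=O)O[C@H]1C[C@]2(CO2)[C@@H](O)[C@@H](O)[C@@]2(C)CC[C@@](O)(C(C)C)[C@H]12 | target

## Step count and risks

Total step count: 23. Longest linear sequence: 23 steps.

**Step 7 (benzilic contraction).**
- What may go wrong: the strongly stabilised diosphenolate may resist rearrangement. Traces of air may cleave it. Protonation at C5 may feed the cis-fused manifold, so that the ring fusion comes out wrong or mixed.
- Fallback: it sets out from 9 and makes the same C3–C4 bond by ester condensation.
  - Alkaline H2O2 cleaves the Cx–C4 bond to the seco diacid F1.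
  - MeI/K2CO3 in DMF gives the dimethyl ester F2.
  - Dieckmann condensation (KOtBu, THF) closes the five-membered ring to the β-keto ester F3. Only this regioisomer keeps an acidic C3–H and survives as its enolate.
  - Krapcho demethoxycarbonylation (LiCl, wet DMSO, 150 °C) removes Cx.
- The fallback comes back to the route at 12. The C5 epimers of 12 can be separated there, and the unwanted one can be recycled by base equilibration.

**Step 10 (C6–H hydroxylation).**
- What may go wrong: the copper-bound oxidant may not reach the C6–H bond of the more flexible seven-membered ring. Imine–enamine tautomerism may scramble C5. The β-hydroxy ketone may dehydrate during work-up.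
- Fallback: it sets out from 12 and activates C6 through unsaturation.
  - TMSCl/NaI/Et3N in MeCN gives the more substituted silyl enol ether F4.
  - Saegusa–Ito oxidation with Pd(OAc)2 gives the C5=C6 enone F5.
  - Copper-catalysed conjugate borylation (B2pin2, CuCl, NaOtBu, Xantphos, MeOH, THF) gives the β-boryl ketone F6.
  - NaBO3·4H2O oxidises the C–B bond with retention.
- The fallback comes back to the route at 16. C6 then depends on the face of boryl-copper addition and C5 on the protonation, so a diastereomer separation must be expected at that point.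

**Step 16 (allylic oxidation).**
- What may go wrong: the cis-disubstituted cycloheptene may be converted only slowly. The allyl radical may be captured at C10. Hydrogen abstraction may compete at C6 next to the silyl ether.
- Fallback: it sets out from 20 and transposes the carbonyl group without radical chemistry.
  - IBX in DMSO at 70 °C gives the C8=C9 en-10-one F7.
  - TBHP/DBU gives the 8,9-epoxy ketone F8, whose epoxide face is irrelevant.
  - Wharton transposition (N2H4·H2O, AcOH, MeOH) gives the C9=C10 en-8-ol F9.
  - Dess–Martin oxidation gives the enone.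
- The fallback comes back to the route at 23.

## Further compounds

F1 | step 7 | seco diacid (Cx and C4 as carboxyl groups) | C[C@]1(CCC(O)=O)[C@H](C(O)=O)CCCCC12OCCO2
F2 | step 7 | dimethyl ester of F1 | C[C@]1(CCC(=O)OC)[C@H](C(=O)OC)CCCCC12OCCO2
F3 | step 7 | β-keto ester (C4 ketone, methoxycarbonyl on C3) | C[C@]12CC(C(=O)OC)C(=O)[C@@H]1CCCCC23OCCO3
F4 | step 10 | C4=C5 trimethylsilyl enol ether | C[C@]12CCC(O[Si](C)(C)C)=C1CCCCC23OCCO3
F5 | step 10 | C5=C6 en-4-one | C[C@]12CCC(=O)C1=CCCCC23OCCO3
F6 | step 10 | 6α-pinacolboryl C4 ketone | C[C@]12CCC(=O)[C@@H]1[C@@H](B3OC(C)(C)C(C)(C)O3)CCCC24OCCO4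
F7 | step 16 | C8=C9 en-10-one | C[C@]12CC[C@@](O)(C(C)C)[C@@H]1[C@@H](O[Si](C)(C)C(C)(C)C)CC=CC2=O
F8 | step 16 | 8α,9α-epoxy-10-ketone | C[C@]12CC[C@@](O)(C(C)C)[C@@H]1[C@@H](O[Si](C)(C)C(C)(C)C)C[C@H]3O[C@H]3C2=O
F9 | step 16 | C9=C10 en-8α-ol | C[C@]12CC[C@@](O)(C(C)C)[C@@H]1[C@@H](O[Si](C)(C)C(C)(C)C)C[C@@H](O)C=C2
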